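**Plan**

- Retrosynthesis: the two O–Si bonds are cut first, then the O1–C5 bond of the tetrahydrofuran (giving a 1,4-diaryl-1,4-diol), then both aryl–C(carbinol) bonds (giving a meso C4 diamide and two copies of one aryl bromide); inside that bromide the aryl–C7 bond and the C8–O aryl ether bond are cut.
- Forward: the side-chain aryl bromide is built (ether, ketone, carbinol, silyl ether), two copies are joined to the meso-2,3-dimethylsuccinic unit, the diketone is reduced, and the tetrahydrofuran, the only ring made, closes in the penultimate step.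
- Stereochemistry: C8/C8′ (S) come from methyl (R)-lactate by invertive Mitsunobu etherification; C7/C7′ (R) from chelation-controlled ketone reduction; C3/C4 (cis) from the meso diacid; C2/C5 from thermodynamic control during ring closure.
- Enabling feature: C2 and C5 of the tetrahydrofuran ring are each benzylic to a para-alkoxy arene, so both ring C–O bonds ionize reversibly, while C3 and C4 carry a cis-dimethyl pair with no epimerization pathway; the ring can therefore settle into the isomer with each aryl trans to its neighbouring methyl.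

Key step: step 9

Remark (assumption): the descriptors read from the structure are 7R,8S and 7′R,8′S in the side chains (C7 = carbinol carbon, C8 = ether-bearing carbon) and 2R,3R,4S,5S in the ring (aryls at C2 and C5 cis to each other, each trans to the adjacent methyl, methyls cis). The side-chain hydroxyls are carried as triisopropylsilyl ethers, chosen as the silyl ether most resistant to BF3.

**Route**

Step 1
Reactants: 1 4-bromo-2-methoxyphenol; 2 methyl (R)-lactate
Product: 3 methyl (2S)-2-(4-bromo-2-methoxyphenoxy)propanoate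
Conditions: PPh3, DIAD, THF, 0 °C → rt
Reagents that add atoms: none
Why: Mitsunobu etherification, in which the phenol displaces the activated lactate hydroxyl by SN2 with inversion, so the R lactate carbon becomes the S aryl ether carbon (future C8).

Step 2
Reactants: 3 methyl (2S)-2-(4-bromo-2-methoxyphenoxy)propanoate
Product: 4 (2S)-2-(4-bromo-2-methoxyphenoxy)-N-methoxy-N-methylpropanamide
Conditions: MeNH(OMe)·HCl, iPrMgCl, THF, −20 °C
Reagents that add atoms: N,O-dimethylhydroxylamine hydrochloride, CNOC.Cl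
Why: Weinreb amide formation by ester aminolysis with the chloromagnesium amide is fast at −20 °C, where neither deprotonation of the α-aryloxy stereocentre nor halogen–magnesium exchange at the aryl bromide should compete.

Step 3
Reactants: 4 (2S)-2-(4-bromo-2-methoxyphenoxy)-N-methoxy-N-methylpropanamide; 5 4-bromo-1,2-dimethoxybenzene
Product: 7 (2S)-2-(4-bromo-2-methoxyphenoxy)-1-(3,4-dimethoxyphenyl)propan-1-one, via aryl Grignard reagent 6 (not isolated)
Conditions: 5, Mg, THF, reflux; then 4, THF, 0 °C; aq. NH4Cl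
Reagents that add atoms: none
Why: Weinreb ketone synthesis, in which the Grignard reagent adds once to give a chelated tetrahedral adduct that releases the ketone only on work-up, so over-addition and enolization of the α-aryloxy ketone are avoided and the aryl bromide is left alone.

Step 4
Reactants: 7 (2S)-2-(4-bromo-2-methoxyphenoxy)-1-(3,4-dimethoxyphenyl)propan-1-one
Product: 8 (1R,2S)-2-(4-bromo-2-methoxyphenoxy)-1-(3,4-dimethoxyphenyl)propan-1-ol
Conditions: Zn(BH4)2, Et2O/THF, −20 → 0 °C
Reagents that add atoms: none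
Why: Chelation-controlled (Cram-chelate) hydride reduction, in which zinc bridges the carbonyl and α-aryloxy oxygens and hydride enters from the face of the C8 hydrogen, opposite the C8 methyl, which should set C7 as R (anti, erythro to 8S).

Step 5
Reactants: 8 (1R,2S)-2-(4-bromo-2-methoxyphenoxy)-1-(3,4-dimethoxyphenyl)propan-1-ol
Product: 9 [(1R,2S)-2-(4-bromo-2-methoxyphenoxy)-1-(3,4-dimethoxyphenyl)propoxy]tri(propan-2-yl)silane
Conditions: TIPSOTf, 2,6-lutidine, CH2Cl2, 0 °C → rt
Reagents that add atoms: triisopropylsilyl trifluoromethanesulfonate, CC(C)[Si](C(C)C)(C(C)C)OS(=O)(=O)C(F)(F)F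
Why: Silylation of a secondary alcohol with a silyl triflate and a hindered pyridine base gives an ether that tolerates aryllithium chemistry and is bulky and weakly Lewis basic enough to resist BF3 in step 9.

Step 6
Reactants: 10 meso-2,3-dimethylsuccinic acid
Product: 11 (2R,3S)-N1,N4-dimethoxy-N1,N4,2,3-tetramethylbutanediamide
Conditions: MeNH(OMe)·HCl, EDC·HCl, HOBt (cat.), iPr2NEt, CH2Cl2, 0 °C → rt
Reagents that add atoms: N,O-dimethylhydroxylamine hydrochloride, CNOC.Cl
Why: Carbodiimide-mediated amide coupling (through the cyclic anhydride and the HOBt ester) converts both carboxyl groups under mild, weakly basic conditions that should leave the meso centres untouched.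

Step 7
Reactants: 9 [(1R,2S)-2-(4-bromo-2-methoxyphenoxy)-1-(3,4-dimethoxyphenyl)propoxy]tri(propan-2-yl)silane (2.2 equiv); 11 (2R,3S)-N1,N4-dimethoxy-N1,N4,2,3-tetramethylbutanediamide
Product: 13 meso-core diketone (2R,3S)-1,4-bis(4-{[(1R,2S)-1-(3,4-dimethoxyphenyl)-1-[(triisopropylsilyl)oxy]propan-2-yl]oxy}-3-methoxyphenyl)-2,3-dimethylbutane-1,4-dione, via aryllithium 12 (not isolated)
Conditions: 9, t-BuLi (2 equiv per bromide), THF, −78 °C; then 11, −78 → 0 °C; aq. NH4Cl
Reagents that add atoms: none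
Why: Bromine–lithium exchange followed by a twofold Weinreb ketone synthesis, in which each amide takes one aryllithium and is held as a chelated adduct until quench, so the diketone never meets the organolithium and the meso centres should survive.

Step 8
Reactants: 13 meso-core diketone
Product: 14 (2R,3S)-1,4-bis(4-{[(1R,2S)-1-(3,4-dimethoxyphenyl)-1-[(triisopropylsilyl)oxy]propan-2-yl]oxy}-3-methoxyphenyl)-2,3-dimethylbutane-1,4-diol (mixture of C1/C4 carbinol epimers)
Conditions: NaBH4, MeOH/THF, 0 °C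
Reagents that add atoms: none
Why: Borohydride reduction of the two aryl ketones at 0 °C should outpace enolization, so the cis-dimethyl relationship is kept, and the configuration of the new carbinols does not matter because both are ionized in step 9.

Step 9
Reactants: 14 1,4-diol (all carbinol epimers together)
Product: 16 (2R,3R,4S,5S)-2,5-bis(4-{[(1R,2S)-1-(3,4-dimethoxyphenyl)-1-[(triisopropylsilyl)oxy]propan-2-yl]oxy}-3-methoxyphenyl)-3,4-dimethyltetrahydrofuran, via kinetic tetrahydrofuran epimer mixture 15 (not isolated)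
Conditions: BF3·OEt2 (0.3 equiv), 4 Å molecular sieves, CH2Cl2, −78 → −20 °C; aq. NaHCO3
Reagents that add atoms: none
Why: BF3 ionizes a core carbinol to a para-alkoxybenzyl (quinone-methide-like) cation, which the remaining hydroxyl captures through oxygen in a 5-exo-trig closure that forms the O1–C5 bond and the tetrahydrofuran ring; this is the known acid-mediated SN1 cyclodehydration of 1,4-diaryl-butane-1,4-diols. Because the product is a doubly benzylic ether, the Lewis acid re-opens and re-closes either ring C–O bond, so the kinetic epimer mixture 15 and every carbinol epimer of 14 should converge on one isomer. C2 and C5 are set under thermodynamic control by the fixed cis-dimethyl pair at C3/C4, each aryl ending trans to its adjacent methyl (2,3-trans, 3,4-cis, 4,5-trans), the arrangement with the fewest vicinal cis contacts. The selectivity needed is ionization at the ring carbons only; the substrate secures it because C7 and C7′ carry a bulky, weakly Lewis-basic triisopropylsilyl ether and an inductively withdrawing β-aryloxy group, both of which disfavour a cation there. Low temperature, a substoichiometric charge of Lewis acid and sieves are chosen so that O-capture outruns Friedel–Crafts capture by the neighbouring arene and E1 loss of the C3/C4 hydrogens.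

Step 10
Reactants: 16 bis(triisopropylsilyl) ether of the target
Product: 17 target, (1R,1′R,2S,2′S)-2,2′-{[(2R,3R,4S,5S)-3,4-dimethyltetrahydrofuran-2,5-diyl]bis[(2-methoxy-4,1-phenylene)oxy]}bis[1-(3,4-dimethoxyphenyl)propan-1-ol]
Conditions: Bu4NF, THF, rt; aq. NH4Cl
Reagents that add atoms: none
Why: Fluoride-mediated desilylation takes place at silicon, so C7 and C7′ keep their R configuration, and the basic medium leaves the acid-sensitive benzylic ether ring intact.

**Compound list**

1 | 4-bromo-2-methoxyphenol | COc1cc(Br)ccc1O | starting material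
2 | methyl (R)-lactate | C[C@@H](O)C(=O)OC | starting material
3 | methyl (2S)-2-(4-bromo-2-methoxyphenoxy)propanoate | C[C@H](Oc1ccc(Br)cc1OC)C(=O)OC | intermediate
4 | (2S)-2-(4-bromo-2-methoxyphenoxy)-N-methoxy-N-methylpropanamide | C[C@H](Oc1ccc(Br)cc1OC)C(=O)N(C)OC | intermediate
5 | 4-bromo-1,2-dimethoxybenzene | COc1ccc(Br)cc1OC | starting material
6 | (3,4-dimethoxyphenyl)magnesium bromide | COc1ccc([Mg]Br)cc1OC | intermediate (not isolated)
7 | (2S)-2-(4-bromo-2-methoxyphenoxy)-1-(3,4-dimethoxyphenyl)propan-1-one | COc1ccc(C(=O)[C@H](C)Oc2ccc(Br)cc2OC)cc1OC | intermediate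
8 | (1R,2S)-2-(4-bromo-2-methoxyphenoxy)-1-(3,4-dimethoxyphenyl)propan-1-ol | COc1ccc([C@@H](O)[C@H](C)Oc2ccc(Br)cc2OC)cc1OC | intermediate
9 | [(1R,2S)-2-(4-bromo-2-methoxyphenoxy)-1-(3,4-dimethoxyphenyl)propoxy]tri(propan-2-yl)silane | COc1ccc([C@@H](O[Si](C(C)C)(C(C)C)C(C)C)[C@H](C)Oc2ccc(Br)cc2OC)cc1OC | intermediate
10 | meso-2,3-dimethylsuccinic acid | OC(=O)[C@@H](C)[C@@H](C)C(O)=O | starting material
11 | (2R,3S)-N1,N4-dimethoxy-N1,N4,2,3-tetramethylbutanediamide | CON(C)C(=O)[C@@H](C)[C@@H](C)C(=O)N(C)OC | intermediate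
12 | aryllithium from 9 (lithium in place of bromine) | COc1ccc([C@@H](O[Si](C(C)C)(C(C)C)C(C)C)[C@H](C)Oc2ccc([Li])cc2OC)cc1OC | intermediate (not isolated)
13 | (2R,3S)-1,4-bis(4-{[(1R,2S)-1-(3,4-dimethoxyphenyl)-1-[(triisopropylsilyl)oxy]propan-2-yl]oxy}-3-methoxyphenyl)-2,3-dimethylbutane-1,4-dione | COc1ccc([C@@H](O[Si](C(C)C)(C(C)C)C(C)C)[C@H](C)Oc2ccc(C(=O)[C@@H](C)[C@@H](C)C(=O)c3ccc(O[C@@H](C)[C@H](O[Si](C(C)C)(C(C)C)C(C)C)c4ccc(OC)c(OC)c4)c(OC)c3)cc2OC)cc1OC | intermediate
14 | corresponding (2R,3S)-2,3-dimethylbutane-1,4-diol, mixture of C1/C4 carbinol epimers | COc1ccc([C@@H](O[Si](C(C)C)(C(C)C)C(C)C)[C@H](C)Oc2ccc(C(O)[C@@H](C)[C@@H](C)C(O)c3ccc(O[C@@H](C)[C@H](O[Si](C(C)C)(C(C)C)C(C)C)c4ccc(OC)c(OC)c4)c(OC)c3)cc2OC)cc1OC | intermediate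
15 | 3,4-cis-dimethyl-2,5-diaryltetrahydrofuran bis(silyl ether), kinetic mixture of C2/C5 epimers | COc1ccc([C@@H](O[Si](C(C)C)(C(C)C)C(C)C)[C@H](C)Oc2ccc(C3OC(c4ccc(O[C@@H](C)[C@H](O[Si](C(C)C)(C(C)C)C(C)C)c5ccc(OC)c(OC)c5)c(OC)c4)[C@H](C)[C@@H]3C)cc2OC)cc1OC | intermediate (not isolated)
16 | (2R,3R,4S,5S)-2,5-bis(4-{[(1R,2S)-1-(3,4-dimethoxyphenyl)-1-[(triisopropylsilyl)oxy]propan-2-yl]oxy}-3-methoxyphenyl)-3,4-dimethyltetrahydrofuran | COc1ccc([C@@H](O[Si](C(C)C)(C(C)C)C(C)C)[C@H](C)Oc2ccc([C@H]3O[C@@H](c4ccc(O[C@@H](C)[C@H](O[Si](C(C)C)(C(C)C)C(C)C)c5ccc(OC)c(OC)c5)c(OC)c4)[C@H](C)[C@@H]3C)cc2OC)cc1OC | intermediate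
17 | (1R,1′R,2S,2′S)-2,2′-{[(2R,3R,4S,5S)-3,4-dimethyltetrahydrofuran-2,5-diyl]bis[(2-methoxy-4,1-phenylene)oxy]}bis[1-(3,4-dimethoxyphenyl)propan-1-ol] | COc1ccc([C@@H](O)[C@H](C)Oc2ccc([C@H]3O[C@@H](c4ccc(O[C@@H](C)[C@H](O)c5ccc(OC)c(OC)c5)c(OC)c4)[C@H](C)[C@@H]3C)cc2OC)cc1OC | target

**Step count**

Total steps: 10. Longest linear sequence: 9 steps (steps 1–5, then 7–10); step 6 is a one-step branch.

**Steps most likely to fail**

Step 9. Several processes could outrun clean O-capture and equilibration: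
- ionization or desilylation at the side-chain benzylic carbons, with loss of the 7R configuration;
- irreversible Friedel–Crafts capture of the ring cation by the neighbouring arene;
- E1 loss of a C3/C4 hydrogen, which would erase the cis-dimethyl relationship;
- equilibration that stops short of a single isomer.

Fallback: the same acid-mediated closure is run on a core without side chains, and the side chains are added afterwards. It sets out from 1 (with 11) and returns at 17.
- Benzylation of 1 (BnBr, K2CO3, DMF) should give 1-(benzyloxy)-4-bromo-2-methoxybenzene F1.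
- Exchange with t-BuLi gives [4-(benzyloxy)-3-methoxyphenyl]lithium F2, which adds twice to 11 to give (2R,3S)-1,4-bis[4-(benzyloxy)-3-methoxyphenyl]-2,3-dimethylbutane-1,4-dione F3.
- NaBH4 gives 1,4-bis[4-(benzyloxy)-3-methoxyphenyl]-2,3-dimethylbutane-1,4-diol F4 as an epimer mixture.
- BF3·OEt2 in CH2Cl2 closes and equilibrates it to (2R,3R,4S,5S)-2,5-bis[4-(benzyloxy)-3-methoxyphenyl]-3,4-dimethyltetrahydrofuran F5.
- Brief hydrogenolysis (H2, Pd/C, EtOAc) frees 4,4′-[(2R,3R,4S,5S)-3,4-dimethyltetrahydrofuran-2,5-diyl]bis(2-methoxyphenol) F6.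
- Twofold Mitsunobu reaction with 2 gives the bis[(S)-lactate ether] dimethyl ester F7.
- MeNH(OMe)·HCl/iPrMgCl gives the bis(N-methoxy-N-methylamide) F8.
- Grignard reagent 6 gives the bis[(S)-α-aryloxy ketone] F9.
- Zn(BH4)2 reduces both carbonyls under chelation control to give 17.

Step 7. The basic aryllithium may deprotonate the α-branched amide, which would leak material into the racemic dimethyl series, or the reaction may stall after one addition and waste the advanced bromide.

Fallback: a non-basic palladium-catalysed Fukuyama coupling. It sets out from 10 (with 12) and returns at 13.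
- EtSH, EDC·HCl and DMAP convert 10 into S,S′-diethyl (2R,3S)-2,3-dimethylbutanebis(thioate) F10.
- Aryllithium 12 is transmetallated with ZnCl2 to the arylzinc chloride F11.
- Coupling of F10 with F11 (PdCl2(PPh3)2 cat., THF/toluene, rt) should give 13; the ketone product is inert to the organozinc.

Step 4. The aryl ether oxygen is a weak donor, so chelation may be incomplete, facial selectivity poor and the C7 epimer hard to remove.

Fallback: Felkin–Anh reduction followed by invertive esterification. It sets out from 7 and returns at 8.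
- LiBH(s-Bu)3 in THF at −78 °C should give (1S,2S)-2-(4-bromo-2-methoxyphenoxy)-1-(3,4-dimethoxyphenyl)propan-1-ol F12.
- Mitsunobu reaction with 4-nitrobenzoic acid (PPh3, DIAD) inverts C1 to give (1R,2S)-2-(4-bromo-2-methoxyphenoxy)-1-(3,4-dimethoxyphenyl)propyl 4-nitrobenzoate F13.
- K2CO3/MeOH releases 8.

**Further compounds**

F1 | step 9 | 1-(benzyloxy)-4-bromo-2-methoxybenzene | COc1cc(Br)ccc1OCc1ccccc1
F2 | step 9 | [4-(benzyloxy)-3-methoxyphenyl]lithium | COc1cc([Li])ccc1OCc1ccccc1
F3 | step 9 | (2R,3S)-1,4-bis[4-(benzyloxy)-3-methoxyphenyl]-2,3-dimethylbutane-1,4-dione | COc1cc(C(=O)[C@@H](C)[C@@H](C)C(=O)c2ccc(OCc3ccccc3)c(OC)c2)ccc1OCc1ccccc1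
F4 | step 9 | 1,4-bis[4-(benzyloxy)-3-methoxyphenyl]-2,3-dimethylbutane-1,4-diol (carbinol epimer mixture) | COc1cc(C(O)[C@@H](C)[C@@H](C)C(O)c2ccc(OCc3ccccc3)c(OC)c2)ccc1OCc1ccccc1
F5 | step 9 | (2R,3R,4S,5S)-2,5-bis[4-(benzyloxy)-3-methoxyphenyl]-3,4-dimethyltetrahydrofuran | COc1cc([C@H]2O[C@@H](c3ccc(OCc4ccccc4)c(OC)c3)[C@H](C)[C@@H]2C)ccc1OCc1ccccc1
F6 | step 9 | 4,4′-[(2R,3R,4S,5S)-3,4-dimethyltetrahydrofuran-2,5-diyl]bis(2-methoxyphenol) | COc1cc([C@H]2O[C@@H](c3ccc(O)c(OC)c3)[C@H](C)[C@@H]2C)ccc1O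
F7 | step 9 | dimethyl (2S,2′S)-2,2′-{[(2R,3R,4S,5S)-3,4-dimethyltetrahydrofuran-2,5-diyl]bis[(2-methoxy-4,1-phenylene)oxy]}dipropanoate | COC(=O)[C@H](C)Oc1ccc([C@H]2O[C@@H](c3ccc(O[C@@H](C)C(=O)OC)c(OC)c3)[C@H](C)[C@@H]2C)cc1OC
F8 | step 9 | corresponding bis(N-methoxy-N-methylpropanamide) | CON(C)C(=O)[C@H](C)Oc1ccc([C@H]2O[C@@H](c3ccc(O[C@@H](C)C(=O)N(C)OC)c(OC)c3)[C@H](C)[C@@H]2C)cc1OC
F9 | step 9 | (2S,2′S)-2,2′-{[(2R,3R,4S,5S)-3,4-dimethyltetrahydrofuran-2,5-diyl]bis[(2-methoxy-4,1-phenylene)oxy]}bis[1-(3,4-dimethoxyphenyl)propan-1-one] | COc1ccc(C(=O)[C@H](C)Oc2ccc([C@H]3O[C@@H](c4ccc(O[C@@H](C)C(=O)c5ccc(OC)c(OC)c5)c(OC)c4)[C@H](C)[C@@H]3C)cc2OC)cc1OC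
F10 | step 7 | S,S′-diethyl (2R,3S)-2,3-dimethylbutanebis(thioate) | CCSC(=O)[C@@H](C)[C@@H](C)C(=O)SCC
F11 | step 7 | arylzinc chloride from 12 (ZnCl in place of lithium) | COc1ccc([C@@H](O[Si](C(C)C)(C(C)C)C(C)C)[C@H](C)Oc2ccc([Zn]Cl)cc2OC)cc1OC
F12 | step 4 | (1S,2S)-2-(4-bromo-2-methoxyphenoxy)-1-(3,4-dimethoxyphenyl)propan-1-ol | COc1ccc([C@H](O)[C@H](C)Oc2ccc(Br)cc2OC)cc1OC
F13 | step 4 | (1R,2S)-2-(4-bromo-2-methoxyphenoxy)-1-(3,4-dimethoxyphenyl)propyl 4-nitrobenzoate | COc1ccc([C@@H](OC(=O)c2ccc([N+](=O)[O-])cc2)[C@H](C)Oc3ccc(Br)cc3OC)cc1OC
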